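**Plan**

1. Retrosynthetic cuts, in order: (a) the ester C–O bond, giving (R)-shikonin and (3Z)-5-methylhexa-3,5-dienoic acid; (b) both aryl–carbonyl bonds of the naphthoquinone, C1–C8a and C4–C4a, in one retro-[4+2]; (c) the bond between the carbinol carbon and the future quinone C2 (aldol); (d) the Z C3=C4 bond of the acid (Wittig).
2. Enabling feature: the 5,8-dihydroxy-1,4-naphthoquinone nucleus is the double enol of 4a,8a-dihydronaphthalene-1,4,5,8-tetraone. Ring B (C4a=C8a flanked by the hydroxyl-bearing C5 and C8) is therefore a latent p-benzoquinone C=C, and C1(=O)–C2=C3–C4(=O) of ring A is the latent bis-enol of a succinic anhydride, a 2,5-bis(silyloxy)furan diene at the complementary oxidation level.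
3. In these terms shikonin is succinic anhydride + 4-methylpent-3-enal + p-benzoquinone − H2O.
4. Forward order: the side chain and its stereocentre are set on a succinate by aldol addition and the succinate is closed to the anhydride. Ring A is then built in one operation (silylation to the furan, Diels–Alder addition to p-benzoquinone, ring opening, enolisation), ring B arriving intact with free hydroxyl groups; acylation with the dienoic acid is last.
5. Stereochemistry: the single stereocentre (R carbinol) comes from an Evans syn aldol with (4S)-4-benzyl-1,3-oxazolidin-2-one; the second aldol centre is sacrificed when it becomes sp2 C2 of the quinone. The Z alkene comes from a salt-free Wittig reaction.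

Key step: step 8

Remark: 5,8-dihydroxy-1,4-naphthoquinones interconvert rapidly between the two tautomers that exchange the quinone and dihydroxybenzene rings; the target is taken as this equilibrating compound, drawn with the side chain on the quinone ring.

**Route**

Step 1
Reactants: 1 (2-carboxyethyl)triphenylphosphonium bromide; 2 methacrolein (2-methylprop-2-enal)
Product: 4 (3Z)-5-methylhexa-3,5-dienoic acid, via sodium ylide carboxylate 3 (not isolated)
Conditions: NaN(SiMe3)2 (2.1 equiv), THF, −78 °C; then 2, −78 °C → rt; cold dilute HCl work-up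
Reagents that add atoms: none
Why: Z-selective Wittig olefination: the salt-free, non-stabilised ylide of the carboxylate should add to the aldehyde under kinetic control through the cis-oxaphosphetane, so the new C3=C4 bond should form Z, while the carboxylate form suppresses both retro-Michael loss of the phosphine and migration of the skipped diene.

Step 2
Reactants: 5 4-tert-butoxy-4-oxobutanoic acid (mono-tert-butyl succinate); 6 (4S)-4-benzyl-1,3-oxazolidin-2-one
Product: 8 tert-butyl 4-[(4S)-4-benzyl-2-oxo-1,3-oxazolidin-3-yl]-4-oxobutanoate, via mixed pivalic anhydride 7 (not isolated)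
Conditions: t-BuCOCl, Et3N, THF, −20 °C; then 6, LiCl, −20 °C → rt
Reagents that add atoms: none
Why: N-acylation of the oxazolidinone through the mixed pivalic anhydride with LiCl/Et3N activation is the standard entry to Evans imides, and attack should occur at the unhindered succinyl carbonyl.

Step 3
Reactants: 9 4-methylpent-3-en-1-ol
Product: 10 4-methylpent-3-enal
Conditions: Dess–Martin periodinane, NaHCO3, CH2Cl2, 0 °C → rt; cold filtration, solution used at once
Reagents that add atoms: none
Why: Dess–Martin oxidation under buffered, non-basic conditions should stop at the β,γ-unsaturated aldehyde without moving the double bond into conjugation.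

Step 4
Reactants: 8 tert-butyl 4-[(4S)-4-benzyl-2-oxo-1,3-oxazolidin-3-yl]-4-oxobutanoate; 10 4-methylpent-3-enal
Product: 13 tert-butyl (3S,4R)-3-{[(4S)-4-benzyl-2-oxo-1,3-oxazolidin-3-yl]carbonyl}-4-hydroxy-7-methyloct-6-enoate, via Z-dibutylboron enolate 11 (not isolated), via dibutylboron aldolate 12 (not isolated)
Conditions: n-Bu2BOTf, i-Pr2NEt, CH2Cl2, −78 → 0 °C; then 10, −78 → 0 °C; pH 7 buffer, MeOH, 30% H2O2, 0 °C
Reagents that add atoms: none
Why: Evans syn aldol: the Z-boron enolate should react through a chair Zimmerman–Traxler transition state on the enolate face away from the benzyl group, setting the carbinol centre R (and the α centre S, erased later), and the hindered tert-butyl ester should not lactonise with the new hydroxyl.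

Step 5
Reactants: 13 tert-butyl (3S,4R)-3-{[(4S)-4-benzyl-2-oxo-1,3-oxazolidin-3-yl]carbonyl}-4-hydroxy-7-methyloct-6-enoate
Product: 14 tert-butyl (3S,4R)-3-{[(4S)-4-benzyl-2-oxo-1,3-oxazolidin-3-yl]carbonyl}-7-methyl-4-[(triethylsilyl)oxy]oct-6-enoate
Conditions: Et3SiOTf, 2,6-lutidine, CH2Cl2, −78 → 0 °C
Reagents that add atoms: triethylsilyl trifluoromethanesulfonate, CC[Si](CC)(CC)OS(=O)(=O)C(F)(F)F
Why: Silyl triflate/2,6-lutidine silylation of a hindered secondary alcohol; the triethylsilyl ether blocks lactonisation and retro-aldol cleavage and is chosen so that it falls off in the acidic finish of step 8.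

Step 6
Reactants: 14 tert-butyl (3S,4R)-3-{[(4S)-4-benzyl-2-oxo-1,3-oxazolidin-3-yl]carbonyl}-7-methyl-4-[(triethylsilyl)oxy]oct-6-enoate
Product: 16 (2S,3R)-2-(2-tert-butoxy-2-oxoethyl)-6-methyl-3-[(triethylsilyl)oxy]hept-5-enoic acid, via lithium peroxycarboxylate 15 (not isolated)
Conditions: LiOH·H2O, 30% H2O2, THF/H2O, 0 °C; then aq. Na2SO3; 0.5 M HCl to pH 4, 0 °C
Reagents that add atoms: hydrogen peroxide, OO
Why: Hydroperoxide cleavage of the imide (selective attack at the exocyclic carbonyl) followed by sulfite reduction of the percarboxylate; the tert-butyl ester, silyl ether and alkene should survive the cold basic medium, and the carbinol centre is not touched.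

Step 7
Reactants: 16 (2S,3R)-2-(2-tert-butoxy-2-oxoethyl)-6-methyl-3-[(triethylsilyl)oxy]hept-5-enoic acid
Product: 18 (3S)-3-[(1R)-4-methyl-1-[(triethylsilyl)oxy]pent-3-en-1-yl]oxolane-2,5-dione, via acid chloride 17 (not isolated)
Conditions: 1-chloro-N,N,2-trimethylprop-1-en-1-amine, CH2Cl2, 0 °C → rt; volatiles removed, rapid filtration through dry silica
Reagents that add atoms: none
Why: Neutral acid chloride formation with the α-chloroenamine, then 5-exo-trig attack of the tert-butyl ester carbonyl oxygen on the acyl chloride and loss of tert-butyl as tert-butyl chloride, the same acylative de-tert-butylation by which N-Boc amino acid chlorides close to N-carboxyanhydrides; no free HCl is formed, so the silyl ether and the trisubstituted alkene should be preserved.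

Step 8
Reactants: 18 (3S)-3-[(1R)-4-methyl-1-[(triethylsilyl)oxy]pent-3-en-1-yl]oxolane-2,5-dione; 19 p-benzoquinone (cyclohexa-2,5-diene-1,4-dione)
Product: 23 (R)-shikonin, 5,8-dihydroxy-2-[(1R)-1-hydroxy-4-methylpent-3-en-1-yl]naphthalene-1,4-dione, via bis(silyloxy)furan 20 (not isolated), via oxa-bridged cycloadduct 21 (not isolated), via O-triethylsilyl shikonin 22 (not isolated)
Conditions: Et3N, Me3SiOTf, Et2O, −20 → 0 °C, decant from Et3NH·OTf, evaporate; then 19 (1.2 equiv), CH2Cl2, −78 → 0 °C (diene added to quinone); then 1 M HCl, THF, 0 °C → rt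
Reagents that add atoms: none
Why: Double O-silylation converts the anhydride into the aromatic 2,5-bis(trimethylsilyloxy)furan 20, a very electron-rich diene locked s-cis whose termini C2 and C5 are the future quinone carbonyl carbons; it adds across one C=C of p-benzoquinone in a normal-electron-demand [4+2] cycloaddition (or the equivalent Mukaiyama–Michael addition and ring closure) to give 21, and dilute acid then collapses the bridging bis-silyl ketal to the ene-dione, lets the two ring-fusion C–H bonds enolise to the aromatic dihydroxy ring and hydrolyses the triethylsilyl ether. The closest known reaction type is the Diels–Alder reaction of 2,5-bis(trimethylsilyloxy)furans derived from succinic anhydrides with quinone and acetylenic dienophiles, which gives para-dioxygenated arenes after loss of the silyl groups. Ring A is closed by this intermolecular [4+2] cycloaddition, suprafacial on both components, with both aryl–carbonyl bonds formed in the one event, while the furan oxygen bridge is a temporary ring that is opened again in the acid stage and ring B arrives intact from the quinone. The four sp3 centres created in 21 (two bridgeheads and two ring-fusion carbons, endo or exo) are all erased on aromatisation, so no new stereocentre has to be controlled, and the carbinol centre is a spectator that should keep its R configuration. The step needs chemoselectivity for the quinone C=C over the prenyl alkene (secured by the match of a donor diene with an acceptor alkene), mono-addition (secured by adding the diene to a slight excess of quinone at −78 °C) and no regiocontrol at all, because both ends of the quinone C=C are equivalent and either orientation leads to the same product. The oxidation levels are complementary, so the naphthazarin nucleus should appear with free hydroxyl groups and without any redox or deprotection step on the ring system.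

Step 9
Reactants: 23 (R)-shikonin; 4 (3Z)-5-methylhexa-3,5-dienoic acid
Product: 24 (1R)-1-(5,8-dihydroxy-1,4-dioxo-1,4-dihydronaphthalen-2-yl)-4-methylpent-3-en-1-yl (3Z)-5-methylhexa-3,5-dienoate
Conditions: DCC, DMAP (0.1 equiv), CH2Cl2, −20 → 0 °C
Reagents that add atoms: none
Why: Steglich esterification: the side-chain secondary hydroxyl should be acylated while the two peri phenols, locked in hydrogen bonds to the quinone carbonyls, stay free, as in known acylations of this alcohol; low temperature and only catalytic DMAP should keep the skipped Z-diene out of conjugation, and the configuration is retained because only the O–H bond reacts.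

**Compound list**

1 | (2-carboxyethyl)triphenylphosphonium bromide | OC(=O)CC[P+](c1ccccc1)(c1ccccc1)c1ccccc1.[Br-] | starting material
2 | methacrolein (2-methylprop-2-enal) | CC(=C)C=O | starting material
3 | sodium 3-(triphenyl-λ5-phosphanylidene)propanoate | [Na+].[O-]C(=O)CC=P(c1ccccc1)(c1ccccc1)c1ccccc1 | intermediate
4 | (3Z)-5-methylhexa-3,5-dienoic acid | C=C(C)/C=C\CC(=O)O | intermediate
5 | 4-tert-butoxy-4-oxobutanoic acid | CC(C)(C)OC(=O)CCC(=O)O | starting material
6 | (4S)-4-benzyl-1,3-oxazolidin-2-one | O=C1N[C@@H](Cc2ccccc2)CO1 | starting material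
7 | 4-tert-butoxy-4-oxobutanoic 2,2-dimethylpropanoic anhydride | CC(C)(C)OC(=O)CCC(=O)OC(=O)C(C)(C)C | intermediate
8 | tert-butyl 4-[(4S)-4-benzyl-2-oxo-1,3-oxazolidin-3-yl]-4-oxobutanoate | CC(C)(C)OC(=O)CCC(=O)N1[C@@H](Cc2ccccc2)COC1=O | intermediate
9 | 4-methylpent-3-en-1-ol | CC(C)=CCCO | starting material
10 | 4-methylpent-3-enal | CC(C)=CCC=O | intermediate
11 | tert-butyl (3Z)-4-[(4S)-4-benzyl-2-oxo-1,3-oxazolidin-3-yl]-4-[(dibutylboranyl)oxy]but-3-enoate | CCCCB(CCCC)O/C(=C\CC(=O)OC(C)(C)C)N1[C@@H](Cc2ccccc2)COC1=O | intermediate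
12 | O-dibutylboranyl derivative (boron aldolate) of 13 | CC(C)=CC[C@@H](OB(CCCC)CCCC)[C@H](CC(=O)OC(C)(C)C)C(=O)N1[C@@H](Cc2ccccc2)COC1=O | intermediate
13 | tert-butyl (3S,4R)-3-{[(4S)-4-benzyl-2-oxo-1,3-oxazolidin-3-yl]carbonyl}-4-hydroxy-7-methyloct-6-enoate | CC(C)=CC[C@@H](O)[C@H](CC(=O)OC(C)(C)C)C(=O)N1[C@@H](Cc2ccccc2)COC1=O | intermediate
14 | tert-butyl (3S,4R)-3-{[(4S)-4-benzyl-2-oxo-1,3-oxazolidin-3-yl]carbonyl}-7-methyl-4-[(triethylsilyl)oxy]oct-6-enoate | CC(C)=CC[C@@H](O[Si](CC)(CC)CC)[C@H](CC(=O)OC(C)(C)C)C(=O)N1[C@@H](Cc2ccccc2)COC1=O | intermediate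
15 | lithium (2S,3R)-2-(2-tert-butoxy-2-oxoethyl)-6-methyl-3-[(triethylsilyl)oxy]hept-5-eneperoxoate | CC(C)=CC[C@@H](O[Si](CC)(CC)CC)[C@H](CC(=O)OC(C)(C)C)C(=O)O[O-].[Li+] | intermediate
16 | (2S,3R)-2-(2-tert-butoxy-2-oxoethyl)-6-methyl-3-[(triethylsilyl)oxy]hept-5-enoic acid | CC(C)=CC[C@@H](O[Si](CC)(CC)CC)[C@H](CC(=O)OC(C)(C)C)C(=O)O | intermediate
17 | tert-butyl (3S,4R)-3-(chlorocarbonyl)-7-methyl-4-[(triethylsilyl)oxy]oct-6-enoate | CC(C)=CC[C@@H](O[Si](CC)(CC)CC)[C@H](CC(=O)OC(C)(C)C)C(=O)Cl | intermediate
18 | (3S)-3-[(1R)-4-methyl-1-[(triethylsilyl)oxy]pent-3-en-1-yl]oxolane-2,5-dione | CC(C)=CC[C@@H](O[Si](CC)(CC)CC)[C@H]1C(=O)OC(=O)C1 | intermediate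
19 | p-benzoquinone (cyclohexa-2,5-diene-1,4-dione) | O=C1C=CC(=O)C=C1 | starting material
20 | 3-[(1R)-4-methyl-1-[(triethylsilyl)oxy]pent-3-en-1-yl]-2,5-bis(trimethylsilyloxy)furan | CC(C)=CC[C@@H](O[Si](CC)(CC)CC)c1cc(O[Si](C)(C)C)oc1O[Si](C)(C)C | intermediate
21 | 2-[(1R)-4-methyl-1-[(triethylsilyl)oxy]pent-3-en-1-yl]-1,4-bis(trimethylsilyloxy)-1,4,4a,8a-tetrahydro-1,4-epoxynaphthalene-5,8-dione (diastereomer mixture at the ring centres) | CC(C)=CC[C@@H](O[Si](CC)(CC)CC)C1=CC2(O[Si](C)(C)C)OC1(O[Si](C)(C)C)C3C2C(=O)C=CC3=O | intermediate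
22 | 5,8-dihydroxy-2-[(1R)-4-methyl-1-[(triethylsilyl)oxy]pent-3-en-1-yl]naphthalene-1,4-dione | CC(C)=CC[C@@H](O[Si](CC)(CC)CC)C1=CC(=O)c2c(O)ccc(O)c2C1=O | intermediate
23 | (R)-shikonin, 5,8-dihydroxy-2-[(1R)-1-hydroxy-4-methylpent-3-en-1-yl]naphthalene-1,4-dione | CC(C)=CC[C@@H](O)C1=CC(=O)c2c(O)ccc(O)c2C1=O | intermediate
24 | (1R)-1-(5,8-dihydroxy-1,4-dioxo-1,4-dihydronaphthalen-2-yl)-4-methylpent-3-en-1-yl (3Z)-5-methylhexa-3,5-dienoate | C=C(C)/C=C\CC(=O)O[C@H](CC=C(C)C)C1=CC(=O)c2c(O)ccc(O)c2C1=O | target

**Totals and risks**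

Total step count: 9. Longest linear sequence: 7 steps (steps 2, 4, 5, 6, 7, 8, 9).

Steps most likely to fail, riskiest first:

1. Step 8. Once the anhydride has become the electron-rich silyloxyfuran, the allylic silyloxy group may ionise or eliminate (loss of the side-chain oxygen and of the stereocentre), or the quinone may undergo conjugate addition without ring closure. The fallback moves the side chain from the diene to the dienophile and uses the parent diene, relying on the fact that 2- and 6-substituted naphthazarins are the same compound. It sets out from aldehyde 10 and rejoins the route at shikonin 23. (2,5-Dimethoxyphenyl)lithium (from 2-bromo-1,4-dimethoxybenzene and n-BuLi, THF, −78 °C) would be added to 10 to give racemic 1-(2,5-dimethoxyphenyl)-4-methylpent-3-en-1-ol F1. Dess–Martin oxidation would give 1-(2,5-dimethoxyphenyl)-4-methylpent-3-en-1-one F2. Reduction with (+)-B-chlorodiisopinocampheylborane (THF, −25 °C) should give (1R)-1-(2,5-dimethoxyphenyl)-4-methylpent-3-en-1-ol F3, the sense following the behaviour of aryl alkyl ketones. Oxidation with (NH4)2Ce(NO3)6 in MeCN/H2O at 0 °C should give 2-[(1R)-1-hydroxy-4-methylpent-3-en-1-yl]cyclohexa-2,5-diene-1,4-dione F4. Its unsubstituted C5=C6 bond would then take up 2,5-bis(trimethylsilyloxy)furan F5 (from succinic anhydride, Me3SiCl, Et3N, ZnCl2, MeCN; used in excess, which also silylates the hydroxyl) to give 1,4-bis(trimethylsilyloxy)-6-[(1R)-4-methyl-1-(trimethylsilyloxy)pent-3-en-1-yl]-1,4,4a,8a-tetrahydro-1,4-epoxynaphthalene-5,8-dione F6. Dilute HCl in THF should convert this into 23.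

2. Step 4. The β,γ-double bond of aldehyde 10 may migrate into conjugation, or the aldehyde may self-condense, under the amine/boron triflate conditions, so that the aldol partner is lost. The fallback builds the prenyl group after the aldol from a stable aldehyde; it sets out from imide 8 and rejoins at silyl ether 14. The same boron aldol of 8 with 3-[(4-methoxybenzyl)oxy]propanal should give tert-butyl (3S,4R)-3-{[(4S)-4-benzyl-2-oxo-1,3-oxazolidin-3-yl]carbonyl}-4-hydroxy-6-[(4-methoxybenzyl)oxy]hexanoate F7. Et3SiOTf/2,6-lutidine would give tert-butyl (3S,4R)-3-{[(4S)-4-benzyl-2-oxo-1,3-oxazolidin-3-yl]carbonyl}-6-[(4-methoxybenzyl)oxy]-4-[(triethylsilyl)oxy]hexanoate F8. DDQ in CH2Cl2/pH 7 buffer would free tert-butyl (3S,4R)-3-{[(4S)-4-benzyl-2-oxo-1,3-oxazolidin-3-yl]carbonyl}-6-hydroxy-4-[(triethylsilyl)oxy]hexanoate F9, which would be oxidised at once (Dess–Martin periodinane) to tert-butyl (3S,4R)-3-{[(4S)-4-benzyl-2-oxo-1,3-oxazolidin-3-yl]carbonyl}-6-oxo-4-[(triethylsilyl)oxy]hexanoate F10. Wittig reaction with isopropylidenetriphenylphosphorane (from isopropyltriphenylphosphonium iodide and NaN(SiMe3)2, THF, −78 °C) should then give 14.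

3. Step 7. If the tert-butyl cation loses a proton instead of collapsing to the chloride, the HCl released may cleave the silyl ether or add to the alkene, or the ring closure may stall at the acid chloride. The fallback separates ester cleavage from ring closure; it sets out from acid 16 and rejoins at anhydride 18. Me3SiOTf/2,6-lutidine (CH2Cl2, 0 °C → rt) followed by a buffered aqueous work-up should cleave the tert-butyl ester to (2S)-2-[(1R)-4-methyl-1-[(triethylsilyl)oxy]pent-3-en-1-yl]butanedioic acid F11, and DCC in CH2Cl2 at 0 °C should dehydrate it to 18.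

**Further compounds**

F1 | step 8 | 1-(2,5-dimethoxyphenyl)-4-methylpent-3-en-1-ol (racemic) | COc1ccc(OC)c(C(O)CC=C(C)C)c1
F2 | step 8 | 1-(2,5-dimethoxyphenyl)-4-methylpent-3-en-1-one | COc1ccc(OC)c(C(=O)CC=C(C)C)c1
F3 | step 8 | (1R)-1-(2,5-dimethoxyphenyl)-4-methylpent-3-en-1-ol | COc1ccc(OC)c([C@H](O)CC=C(C)C)c1
F4 | step 8 | 2-[(1R)-1-hydroxy-4-methylpent-3-en-1-yl]cyclohexa-2,5-diene-1,4-dione | CC(C)=CC[C@@H](O)C1=CC(=O)C=CC1=O
F5 | step 8 | 2,5-bis(trimethylsilyloxy)furan | C[Si](C)(C)Oc1ccc(O[Si](C)(C)C)o1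
F6 | step 8 | 1,4-bis(trimethylsilyloxy)-6-[(1R)-4-methyl-1-(trimethylsilyloxy)pent-3-en-1-yl]-1,4,4a,8a-tetrahydro-1,4-epoxynaphthalene-5,8-dione | CC(C)=CC[C@@H](O[Si](C)(C)C)C1=CC(=O)C2C(C1=O)C1(O[Si](C)(C)C)C=CC2(O[Si](C)(C)C)O1
F7 | step 4 | tert-butyl (3S,4R)-3-{[(4S)-4-benzyl-2-oxo-1,3-oxazolidin-3-yl]carbonyl}-4-hydroxy-6-[(4-methoxybenzyl)oxy]hexanoate | COc1ccc(COCC[C@@H](O)[C@H](CC(=O)OC(C)(C)C)C(=O)N2[C@@H](Cc3ccccc3)COC2=O)cc1
F8 | step 4 | tert-butyl (3S,4R)-3-{[(4S)-4-benzyl-2-oxo-1,3-oxazolidin-3-yl]carbonyl}-6-[(4-methoxybenzyl)oxy]-4-[(triethylsilyl)oxy]hexanoate | COc1ccc(COCC[C@@H](O[Si](CC)(CC)CC)[C@H](CC(=O)OC(C)(C)C)C(=O)N2[C@@H](Cc3ccccc3)COC2=O)cc1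
F9 | step 4 | tert-butyl (3S,4R)-3-{[(4S)-4-benzyl-2-oxo-1,3-oxazolidin-3-yl]carbonyl}-6-hydroxy-4-[(triethylsilyl)oxy]hexanoate | OCC[C@@H](O[Si](CC)(CC)CC)[C@H](CC(=O)OC(C)(C)C)C(=O)N1[C@@H](Cc2ccccc2)COC1=O
F10 | step 4 | tert-butyl (3S,4R)-3-{[(4S)-4-benzyl-2-oxo-1,3-oxazolidin-3-yl]carbonyl}-6-oxo-4-[(triethylsilyl)oxy]hexanoate | O=CC[C@@H](O[Si](CC)(CC)CC)[C@H](CC(=O)OC(C)(C)C)C(=O)N1[C@@H](Cc2ccccc2)COC1=O
F11 | step 7 | (2S)-2-[(1R)-4-methyl-1-[(triethylsilyl)oxy]pent-3-en-1-yl]butanedioic acid | CC(C)=CC[C@@H](O[Si](CC)(CC)CC)[C@H](CC(=O)O)C(=O)O
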